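The flask is read at 2.0 min, so the question is what each nucleophile has done by then.

    2 nucleophile → homo dimer (k1 = 1.59 M⁻¹ s⁻¹)
    electrophile + product ⇌ idle adduct, settled at all times (K2 = 500 M⁻¹)
    acid set free + free base ⇌ salt of the base (K3 = 39.0 M⁻¹, k3 = 27.0 M⁻¹ s⁻¹)
    nucleophile + acid set free ⇌ protonated nucleophile, settled at all times (K4 = 8530 M⁻¹)
    electrophile + nucleophile → acid set free + product (k5 = 0.137 M⁻¹ s⁻¹)

- Thursday's: electrophile 0.10 M; nucleophile 0.180 M; free base 0.0800 M; time 2.0 min
- Friday's: electrophile 0.10 M; nucleophile 0.180 M; free base 0.160 M; time 2.0 min

- a species is counted by the electrophile in it: one idle adduct counts as two
- amounts and yields of product count idle adduct too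
- a doubled species enters its step squared and goes two at a time
- in an amount of product, one idle adduct counts as one product
- what has gone from electrophile into another species counts as reacted, even if it can come back
- run time (Thursday's): 2.0 min

* part of the electrophile that has reacted at the end, Thursday's
* part of the electrophile that has reacted at the end, Friday's
* what raising the concentration of free base from its lowest to its highest value here does to the part of the electrophile that has reacted (changes below 5 percentage points count as none) (no change / it rises / it falls)

*What does a nucleophile choose between?* Another nucleophile or the electrophile. In the symmetric case, equal concentrations use nucleophile equally by both routes, which puts the scale's zero at a ratio of 1. Here that ratio is 23.2: the selectivity factor S, nucleophile used by dimer formation over nucleophile used by coupling at equal concentrations of the partners.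

*And with Thursday's charges?* Multiply S by nucleophile over electrophile, which gives 41.8 at the start, so dimer formation takes nearly all of the first nucleophile used.

*Does the nucleophile last the run?* Its first half-life by dimer formation, 1.75 s, is far shorter than the run, so as an approximation I integrate down to zero free nucleophile.

*How much coupling, then?* Dividing the two rates and integrating, with electrophile held at its charge, gives (electrophile/S)·ln(1 + S·nucleophile/electrophile), or 0.0162 M.

*Is that the reacted part?* No. The idle adduct's constant times the charged electrophile is 50, far above 1, so at the start nearly all product takes a second electrophile. Two electrophile go per coupling, which gives 32.4%. Free base is not in this formula, so I give Friday's the same figure and expect no change.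

*Where is that weak?* Electrophile falls during the run, which puts my figure on the high side. Acid also goes to the nucleophile first: on Thursday's charges, constant times charge is 1500 against 3.1 for the free base, and I have not counted that bound nucleophile.

The forecast says 33% for Thursday's and 32% for Friday's, with no change, holding that “doubling the base only slightly changes the small buffering of free nucleophile”.

The simulation gives 25.1% on Thursday's and 25.6% on Friday's, no change (0.45 percentage points), so the trend stands, and the forecast's figures and mine are higher than these. On Friday's, the dimer-to-coupling rate ratio, S times free nucleophile over electrophile, falls from 42 just after the start to 0.50 at 2.00 min, and half of the dimer turnover up to then is done by 1.42 s. For Friday's flask with 0.40 M of electrophile, S gives a reacted part of 21.0%; the simulation gives 18.7%.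

All constants are those of an exercise; no experiment stands behind them.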